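The route rests on cutting the C1–C2 bond of ring A. That ring carries oxygen on C2, C4 and C6 and the aroyl carbonyl on C1, the pattern left when a linear 3,5,7-triketo ester acylates its own ester carbon with the methylene next to the aryl ketone. One base-mediated Claisen closure therefore creates the complete 2,4,6-trihydroxybenzophenone core, carbocycle and ketone in place, so no Friedel–Crafts step is needed. The precursor is an open-chain methyl 3,5,7-trioxoheptanoate capped at C7 by a MOM-protected 4-hydroxyphenyl group, released from a dioxinone under neutral conditions immediately before use. C3/C5 prenylation, C4 O-methylation and MOM removal complete the synthesis.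

Key step: step 6

Assumption: the target has no stereocentre and no stereogenic double bond (each prenyl terminus carries two methyl groups), so it is achiral and only constitution has to be controlled.

Step 1
Reactants: 1 methyl 4-hydroxybenzoate
Product: 2 methyl 4-(methoxymethoxy)benzoate
Conditions: MOMCl (1.3 equiv), i-Pr2NEt (1.5 equiv), CH2Cl2, 0 °C → rt
Reagents that add atoms: chloromethyl methyl ether, COCCl
Why: Williamson-type O-alkylation of the acidic para-acyl phenol by the α-chloro ether should give an aryl acetal that is inert to every basic, organometallic and thermal step that follows.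

Step 2
Reactants: 2 methyl 4-(methoxymethoxy)benzoate
Product: 3 N-methoxy-4-(methoxymethoxy)-N-methylbenzamide
Conditions: MeNH(OMe)·HCl (1.5 equiv), i-PrMgCl (3.0 equiv), THF, −20 → 0 °C; aq. NH4Cl
Reagents that add atoms: N,O-dimethylhydroxylamine hydrochloride, CNOC.Cl
Why: Direct aminolysis of the ester by the chloromagnesium amide (Weinreb amide synthesis) should leave the MOM acetal untouched and supplies an acyl donor that stops at the ketone stage in step 4.

Step 3
Reactants: 4 2,2,6-trimethyl-4H-1,3-dioxin-4-one; 5 acetyl chloride
Product: 7 2,2-dimethyl-6-(2-oxopropyl)-4H-1,3-dioxin-4-one, via lithium dienolate 6 (not isolated)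
Conditions: 4 (2.0 equiv), LiHMDS (commercial, 2.0 equiv), THF, −78 °C; then 5 (1.0 equiv), −78 → −20 °C; aq. NH4Cl
Reagents that add atoms: none
Why: In this vinylogous Claisen-type acylation the dienolate reacts with the acid chloride at its exocyclic γ-carbon, and the second equivalent of dienolate takes up the proton of the more acidic β-keto product (recovered as 4), which should suppress double acylation.

Step 4
Reactants: 7 2,2-dimethyl-6-(2-oxopropyl)-4H-1,3-dioxin-4-one; 3 N-methoxy-4-(methoxymethoxy)-N-methylbenzamide
Product: 10 6-{4-[4-(methoxymethoxy)phenyl]-2,4-dioxobutyl}-2,2-dimethyl-4H-1,3-dioxin-4-one, via dilithium dianion 8 (not isolated), via Weinreb adduct 9 (not isolated)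
Conditions: 7 (1.25 equiv), LDA (commercial, 2.6 equiv), THF, −78 → −40 °C; then 3 (1.0 equiv), −78 → −20 °C; aq. NH4Cl (pH ≈ 5)
Reagents that add atoms: none
Why: In this dianion C-acylation (Weinreb ketone synthesis) the second deprotonation creates the more reactive terminal carbanion, which adds to the amide to give a chelated tetrahedral adduct that collapses only on quench, so neither over-addition nor proton transfer to the product should interfere.

Step 5
Reactants: 10 6-{4-[4-(methoxymethoxy)phenyl]-2,4-dioxobutyl}-2,2-dimethyl-4H-1,3-dioxin-4-one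
Product: 12 methyl 7-[4-(methoxymethoxy)phenyl]-3,5,7-trioxoheptanoate, via acylketene 11 (not isolated)
Conditions: MeOH (10 equiv), PhMe, 110 °C (sealed tube), 1 h; concentrate, use crude without chromatography
Reagents that add atoms: methanol, CO
Why: Thermal retro-hetero-Diels–Alder cycloreversion of the dioxinone expels acetone and the acylketene is trapped by excess methanol faster than it can lactonise, so the triketo ester (an enol mixture, drawn as the keto form) is released under neutral conditions and should not fold prematurely.

Step 6
Reactants: 12 methyl 7-[4-(methoxymethoxy)phenyl]-3,5,7-trioxoheptanoate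
Product: 14 [4-(methoxymethoxy)phenyl](2,4,6-trihydroxyphenyl)methanone, via cyclic trione 13 (not isolated)
Conditions: Mg(OMe)2 (commercial solution in MeOH, 5 equiv), MeOH, rt → 60 °C; then cold 1 M HCl to pH 4–5
Reagents that add atoms: none
Why: Excess magnesium methoxide converts the triketo ester into a magnesium-chelated polyenolate in which C3, C5 and C7 are enolate carbons and only the ester carbon stays electrophilic; the C6 carbanion (future ring carbon C1, between the aryl ketone and the C5 carbonyl) adds to the ester carbonyl (future C2) and methoxide leaves. This is an intramolecular Claisen C-acylation, the reaction type known for 3,5,7-triketo esters giving acylphloroglucinols. Ring A closes in a 6-exo-trig mode (6-enolendo-exo-trig in enolate terms), and tautomerisation of trione 13 to the aromatic triol should make the closure irreversible. No stereocentre is formed. The step needs Claisen selectivity over the C2-to-C7 aldol folding (which would give a biaryl resorcylate), over lactonisation to a pyranone and over retro-Claisen cleavage; full enolisation under anhydrous methoxide, the magnesium template and the weak electrophilicity of the ketone conjugated to the 4-alkoxyphenyl ring should secure it.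

Step 7
Reactants: 14 [4-(methoxymethoxy)phenyl](2,4,6-trihydroxyphenyl)methanone
Product: 16 [4-(methoxymethoxy)phenyl][2,4,6-trihydroxy-3,5-bis(3-methylbut-2-en-1-yl)phenyl]methanone, via monoprenyl triol 15 (not isolated)
Conditions: prenyl bromide (2.2 equiv, slow addition), 10% aq. KOH, 0 °C; then cold dilute HCl to pH 5
Reagents that add atoms: prenyl bromide (1-bromo-3-methylbut-2-ene), CC(C)=CCBr
Why: In this C-alkylation of the ambident acylphloroglucinol phenoxide, water hydrogen-bonds the oxyanions and steers the allylic bromide to the two free ring carbons C3 and C5, each alkylation is followed by rearomatisation, and low temperature with about two equivalents of bromide should limit geminal over-alkylation.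

Step 8
Reactants: 16 [4-(methoxymethoxy)phenyl][2,4,6-trihydroxy-3,5-bis(3-methylbut-2-en-1-yl)phenyl]methanone
Product: 17 [2,6-dihydroxy-4-methoxy-3,5-bis(3-methylbut-2-en-1-yl)phenyl][4-(methoxymethoxy)phenyl]methanone
Conditions: Me2SO4 (1.05 equiv), K2CO3 (1.1 equiv), acetone, rt
Reagents that add atoms: dimethyl sulfate, COS(=O)(=O)OC
Why: In this selective Williamson O-methylation the C4 hydroxyl para to the carbonyl is the most acidic and the only one that cannot hydrogen-bond to the ketone, so one equivalent of weak base and a hard methylating agent should give the C4 methyl ether and leave the C2 and C6 hydroxyls free.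

Step 9
Reactants: 17 [2,6-dihydroxy-4-methoxy-3,5-bis(3-methylbut-2-en-1-yl)phenyl][4-(methoxymethoxy)phenyl]methanone
Product: 18 vismiaphenone D, [2,6-dihydroxy-4-methoxy-3,5-bis(3-methylbut-2-en-1-yl)phenyl](4-hydroxyphenyl)methanone
Conditions: HCl (commercial, ca. 1 M in MeOH), 0 °C → rt, monitored; aq. NaHCO3
Reagents that add atoms: none
Why: Acid-catalysed acetal exchange (MOM ether cleavage) passes the methoxymethyl group to methanol as dimethoxymethane under conditions too mild to protonate the trisubstituted prenyl alkenes, so chroman formation with the neighbouring phenols should be avoided.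

Compound list
1 | methyl 4-hydroxybenzoate | COC(=O)c1ccc(O)cc1 | starting material
2 | methyl 4-(methoxymethoxy)benzoate | COCOc1ccc(C(=O)OC)cc1 | intermediate
3 | N-methoxy-4-(methoxymethoxy)-N-methylbenzamide | COCOc1ccc(C(=O)N(C)OC)cc1 | intermediate
4 | 2,2,6-trimethyl-4H-1,3-dioxin-4-one | CC1=CC(=O)OC(C)(C)O1 | starting material
5 | acetyl chloride | CC(Cl)=O | starting material
6 | lithium 2,2-dimethyl-6-methylidene-6H-1,3-dioxin-4-olate (lithium dienolate of 4) | [Li+].C=C1C=C([O-])OC(C)(C)O1 | intermediate
7 | 2,2-dimethyl-6-(2-oxopropyl)-4H-1,3-dioxin-4-one | CC(=O)CC1=CC(=O)OC(C)(C)O1 | intermediate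
8 | dilithium 2,2-dimethyl-6-(2-oxidoprop-2-en-1-ylidene)-6H-1,3-dioxin-4-olate (dianion of 7) | [Li+].[Li+].C=C([O-])C=C1C=C([O-])OC(C)(C)O1 | intermediate
9 | dilithium salt of the tetrahedral N-methoxy-N-methyl hemiaminal adduct of 8 and 3 | [Li+].[Li+].COCOc1ccc(C([O-])(CC(=O)C=C2C=C([O-])OC(C)(C)O2)N(C)OC)cc1 | intermediate
10 | 6-{4-[4-(methoxymethoxy)phenyl]-2,4-dioxobutyl}-2,2-dimethyl-4H-1,3-dioxin-4-one | COCOc1ccc(C(=O)CC(=O)CC2=CC(=O)OC(C)(C)O2)cc1 | intermediate
11 | 7-[4-(methoxymethoxy)phenyl]hept-1-ene-1,3,5,7-tetrone (acylketene) | COCOc1ccc(C(=O)CC(=O)CC(=O)C=C=O)cc1 | intermediate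
12 | methyl 7-[4-(methoxymethoxy)phenyl]-3,5,7-trioxoheptanoate | COCOc1ccc(C(=O)CC(=O)CC(=O)CC(=O)OC)cc1 | intermediate
13 | 2-[4-(methoxymethoxy)benzoyl]cyclohexane-1,3,5-trione (formed as its magnesium enolate) | COCOc1ccc(C(=O)C2C(=O)CC(=O)CC2=O)cc1 | intermediate
14 | [4-(methoxymethoxy)phenyl](2,4,6-trihydroxyphenyl)methanone | COCOc1ccc(C(=O)c2c(O)cc(O)cc2O)cc1 | intermediate
15 | [4-(methoxymethoxy)phenyl][2,4,6-trihydroxy-3-(3-methylbut-2-en-1-yl)phenyl]methanone | COCOc1ccc(C(=O)c2c(O)cc(O)c(CC=C(C)C)c2O)cc1 | intermediate
16 | [4-(methoxymethoxy)phenyl][2,4,6-trihydroxy-3,5-bis(3-methylbut-2-en-1-yl)phenyl]methanone | COCOc1ccc(C(=O)c2c(O)c(CC=C(C)C)c(O)c(CC=C(C)C)c2O)cc1 | intermediate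
17 | [2,6-dihydroxy-4-methoxy-3,5-bis(3-methylbut-2-en-1-yl)phenyl][4-(methoxymethoxy)phenyl]methanone | COCOc1ccc(C(=O)c2c(O)c(CC=C(C)C)c(OC)c(CC=C(C)C)c2O)cc1 | intermediate
18 | vismiaphenone D, [2,6-dihydroxy-4-methoxy-3,5-bis(3-methylbut-2-en-1-yl)phenyl](4-hydroxyphenyl)methanone (achiral) | COc1c(CC=C(C)C)c(O)c(C(=O)c2ccc(O)cc2)c(O)c1CC=C(C)C | target

Total step count: 9. Longest linear sequence: 8 steps (1, 2, 4, 5, 6, 7, 8, 9 from methyl 4-hydroxybenzoate); step 3 is a one-step side branch.

Steps most likely to fail

Step 6. The chain may fold the other way (C2 carbanion onto the C7 carbonyl, then dehydration to a biaryl resorcylate), lactonise through an enol oxygen, or be cut by methoxide in a retro-Claisen cleavage. The fallback sets out from Weinreb amide 3 and returns at 14, bringing ring A in preformed. Commercial 1,3,5-tris(benzyloxy)benzene would be monobrominated (NBS, CH2Cl2, −78 → 0 °C) to 2-bromo-1,3,5-tris(benzyloxy)benzene F1. Bromine–lithium exchange (n-BuLi, THF, −78 °C) would give [2,4,6-tris(benzyloxy)phenyl]lithium F2, whose addition to 3 should give [4-(methoxymethoxy)phenyl][2,4,6-tris(benzyloxy)phenyl]methanone F3. Hydrogenolysis (H2, Pd/C, EtOAc, rt) should then remove the three benzyl ethers while the MOM acetal and the diaryl ketone persist, giving 14.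

Step 7. Incomplete alkylation, a further alkylation at an already prenylated carbon (dearomatisation to geminal diprenyl cyclohexadienones) and O-prenylation may divide the material. The fallback sets out from 14 and returns at 16. O-Allylation of the two hydroxyls not held by the ketone (allyl bromide 2.2 equiv, K2CO3, acetone, reflux) should give [2-hydroxy-4,6-bis(prop-2-en-1-yloxy)phenyl][4-(methoxymethoxy)phenyl]methanone F4. A double aromatic Claisen rearrangement (N,N-diethylaniline, 190 °C) can only end at C3 and C5, because an unsubstituted allyl group gives the same product by ortho or by para (Claisen–Cope) delivery; this should give [2,4,6-trihydroxy-3,5-di(prop-2-en-1-yl)phenyl][4-(methoxymethoxy)phenyl]methanone F5. Olefin cross-metathesis with 2-methyl-2-butene (Grubbs second-generation catalyst, CH2Cl2, 40 °C) would then turn both allyl groups into prenyl groups and give 16.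

Step 8. Alkylation may not stop at one oxygen, or the ambident phenoxide may take the methyl group on carbon (C3 or C5) with loss of aromaticity. The fallback sets out from 16 and returns at 17 without any new intermediate: a Mitsunobu etherification with methanol (PPh3, DIAD, THF, 0 °C → rt). In this neutral redox condensation only the most acidic hydroxyl (C4–OH) is deprotonated by the betaine and attacks the methoxyphosphonium ion through oxygen, so no free carbonate-generated phenoxide is present.

Further compounds
F1 | step 6 | 2-bromo-1,3,5-tris(benzyloxy)benzene | Brc1c(OCc2ccccc2)cc(OCc2ccccc2)cc1OCc1ccccc1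
F2 | step 6 | [2,4,6-tris(benzyloxy)phenyl]lithium | [Li]c1c(OCc2ccccc2)cc(OCc2ccccc2)cc1OCc1ccccc1
F3 | step 6 | [4-(methoxymethoxy)phenyl][2,4,6-tris(benzyloxy)phenyl]methanone | COCOc1ccc(C(=O)c2c(OCc3ccccc3)cc(OCc3ccccc3)cc2OCc2ccccc2)cc1
F4 | step 7 | [2-hydroxy-4,6-bis(prop-2-en-1-yloxy)phenyl][4-(methoxymethoxy)phenyl]methanone | COCOc1ccc(C(=O)c2c(O)cc(OCC=C)cc2OCC=C)cc1
F5 | step 7 | [2,4,6-trihydroxy-3,5-di(prop-2-en-1-yl)phenyl][4-(methoxymethoxy)phenyl]methanone | COCOc1ccc(C(=O)c2c(O)c(CC=C)c(O)c(CC=C)c2O)cc1
F0 | step 8 | none | none
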